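The plan rests on cutting the two C4–C4a bonds. Each C4 carbonyl sits on C4a of a phloroglucinol-type ring A. The two ring A carbons ortho to O1 are equivalent, so an aryl ether of 3,5-bis(benzyloxy)phenol can be acylated only to the 5,7-pattern. One twofold intramolecular Friedel–Crafts acylation therefore closes both rings C and leaves C2, C3, C2'' and C3'' untouched. Its substrate is the C2-symmetric all-R succinic acid that bears an aryloxy(4-methoxyphenyl)methyl group on each α-carbon. To reach it without a β-aryloxy enolate, the C3–C3'' bond is made first and both ethers are formed by arylation on oxygen.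

Key step: step 9

Remarks on the chemistry
- The descriptors 2R,3R,2''R,3''R mean 2,3-cis and 2'',3''-cis rings C. The all-R diacid and its tetrabenzyl cyclisation product were checked centre by centre against the target and carry the same array, so neither structure needs correcting.
- An enolate next to an aryloxy-bearing carbon expels aryloxide. A 4-methoxybenzylic carbinol that is activated near a γ-carbonyl group or a second carbinol cyclises. The route therefore never breaks a C2–O bond and never enolises C3 once O1 is arylated.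
- The succinate carbons are labelled S before and R after benzylic oxygenation only because the ranking of their substituents changes.
- [3,5-Bis(benzyloxy)phenyl]boronic acid is assumed to be purchasable.

Step 1
Reactants: 1 3-(4-methoxyphenyl)propanoyl chloride; 2 (R)-4-isopropyl-1,3-oxazolidin-2-one
Product: 3 (R)-4-isopropyl-3-[3-(4-methoxyphenyl)propanoyl]-1,3-oxazolidin-2-one
Conditions: 2, n-BuLi, THF, −78 °C; then 1, −78 → 0 °C
Reagents that add atoms: none
Why: N-acylation of the lithiated oxazolidinone by an acid chloride is routine and creates no stereocentre.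

Step 2
Reactants: 3 (two molecules)
Product: 4 (2S,3S)-2,3-bis(4-methoxybenzyl)-1,4-bis[(R)-4-isopropyl-2-oxo-1,3-oxazolidin-3-yl]butane-1,4-dione
Conditions: LiN(i-Pr)2, THF, −78 °C; TiCl4, −78 → 0 °C
Reagents that add atoms: none
Why: Oxidative enolate homocoupling (one-electron oxidation of the chelated Z-lithium enolate by tetravalent titanium) is established for 3-arylpropanoyl oxazolidinones, and because each isopropyl group shields one enolate face the (R)-auxiliary should set both new centres as S and give the C2-symmetric dimer.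

Step 3
Reactants: 4
Product: 5 (2S,3S)-2,3-bis(4-methoxybenzyl)butanedioic acid
Conditions: LiOH, H2O2, THF/H2O, 0 °C; Na2SO3; HCl to pH 2
Reagents that add atoms: hydrogen peroxide, OO
Why: Hydroperoxide-mediated auxiliary cleavage attacks the exocyclic imide carbonyl selectively, and the α-centres carry no β-leaving group at this stage, so they should survive the mild base.

Step 4
Reactants: 5
Product: 6 (3R,3aR,6R,6aR)-3,6-bis(4-methoxyphenyl)tetrahydrofuro[3,4-c]furan-1,4-dione (cis-fused dilactone, both aryl groups exo)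
Conditions: DDQ (2.5 equiv), 1,4-dioxane, 80 °C
Reagents that add atoms: none
Why: In this oxidative benzylic C–H lactonisation DDQ abstracts hydride from each 4-methoxybenzylic CH2 and the γ-carboxyl group traps the cation in a 5-exo closure; each aryl group settles on the convex face trans to the neighbouring carbonyl substituent, and reversible ionisation lets the exo,exo isomer (both new centres R) accumulate.

Step 5
Reactants: 6
Product: 7 (2R,3R)-2,3-bis[(R)-hydroxy(4-methoxyphenyl)methyl]-N1,N4-dimethoxy-N1,N4-dimethylbutanediamide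
Conditions: MeNH(OMe), AlMe3, CH2Cl2, 0 °C → rt; aq. KNaC4H4O6
Reagents that add atoms: N,O-dimethylhydroxylamine, CNOC
Why: Aluminium-amide aminolysis of a lactone cleaves only the acyl–oxygen bonds, so all four centres are kept, and it masks the carboxyl groups as tertiary amides that do not relactonise readily while the carbinols are free.

Step 6
Reactants: 7; 8 [3,5-bis(benzyloxy)phenyl]boronic acid
Product: 9 (2R,3R)-2,3-bis{(R)-[3,5-bis(benzyloxy)phenoxy](4-methoxyphenyl)methyl}-N1,N4-dimethoxy-N1,N4-dimethylbutanediamide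
Conditions: 8 (5 equiv), Cu(OAc)2 (0.4 equiv), DMAP, 4 Å molecular sieves, O2 (1 atm), CH2Cl2, rt
Reagents that add atoms: none
Why: Chan–Lam O-arylation of a secondary alcohol builds the O1–C8a bonds at oxygen under near-neutral conditions, so the ionisable 4-methoxybenzylic C–O bonds are never broken and both carbinol centres are retained as R.

Step 7
Reactants: 9
Product: 10 (2R,3R)-2,3-bis{(R)-[3,5-bis(benzyloxy)phenoxy](4-methoxyphenyl)methyl}butanedial
Conditions: i-Bu2AlH, THF, −78 → −40 °C; cold aq. KNaC4H4O6; used crude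
Reagents that add atoms: none
Why: Hydride reduction of an N-methoxy-N-methylamide stops at the chelated tetrahedral aluminium adduct, so the aldehyde appears only on cold neutral work-up and base-induced loss of aryloxide or epimerisation at C3 is avoided.

Step 8
Reactants: 10
Product: 11 (2R,3R)-2,3-bis{(R)-[3,5-bis(benzyloxy)phenoxy](4-methoxyphenyl)methyl}butanedioic acid
Conditions: PhI(OAc)2 (2.5 equiv), TEMPO (cat.), MeCN/H2O, 0 °C → rt
Reagents that add atoms: water, O
Why: Oxoammonium oxidation of the aldehyde hydrates runs at slightly acidic pH and without hypochlorite, which spares the chlorination-prone trialkoxyarenes, the aryl ethers and the C3 centres.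

Step 9
Reactants: 11
Product: 15 (2R,3R,2''R,3''R)-5,7,5'',7''-tetrakis(benzyloxy)-4',4'''-dimethoxy-3,3''-biflavanone, via cyclic anhydride 12 (not isolated), via keto acid 13 (not isolated), via mixed anhydride 14 (not isolated)
Conditions: (CF3CO)2O (6 equiv), CH2Cl2, −20 → 0 °C
Reagents that add atoms: none
Why: (CF3CO)2O first dehydrates the 1,4-diacid to the five-membered anhydride 12, and the carbonyl next to C3, activated by the CF3CO2H released, is attacked by the ring A carbon ortho to O1 and para to a benzyloxy group, after which the Wheland intermediate rearomatises and the anhydride opens to keto acid 13. The freed carboxyl group is reactivated as mixed anhydride 14 and the second ring A repeats the event, so this is the known trifluoroacetic-anhydride-mediated Friedel–Crafts cyclisation of 3-aryloxypropanoic acids to chroman-4-ones, run twice in one molecule. Each ring C closes in a 6-exo-trig mode at the acyl carbon (endo with respect to the arene π bond), which should outrun the seven-membered closure through the distal carbonyl. No stereocentre is created and no bond to C2, C3, C2'' or C3'' is broken, so the all-R array of 11 passes unchanged into the 2,3-cis, 2'',3''-cis product. Regiochemistry needs no control because the two carbons ortho to O1 are equivalent and the para carbon cannot reach the acyl group. The step needs chemoselectivity only: acylation must outrun ionisation of the 4-methoxybenzylic C2–O1 bond (which would end in γ-lactone formation with loss of the phenol) and enolisation or ketene formation at C3, and this is secured by the highly nucleophilic trioxygenated ring, the absence of base and of strong Lewis acid, and the low temperature.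

Step 10
Reactants: 15
Product: 16 (2R,3R,2''R,3''R)-5,7,5'',7''-tetrahydroxy-4',4'''-dimethoxy-3,3''-biflavanone (target)
Conditions: H2 (1 atm), Pd/C (10%), EtOAc, rt
Reagents that add atoms: none
Why: Catalytic hydrogenolysis removes the four primary O-benzyl groups faster than it attacks the hindered secondary C2–O1 bond, and the neutral medium keeps the epimerisable 2,3-cis centres and the ring C ether intact.

Compound list
1 | 3-(4-methoxyphenyl)propanoyl chloride | COc1ccc(CCC(=O)Cl)cc1 | starting material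
2 | (R)-4-isopropyl-1,3-oxazolidin-2-one | CC(C)[C@@H]1COC(=O)N1 | starting material
3 | (R)-4-isopropyl-3-[3-(4-methoxyphenyl)propanoyl]-1,3-oxazolidin-2-one | COc1ccc(CCC(=O)N2C(=O)OC[C@H]2C(C)C)cc1 | intermediate
4 | (2S,3S)-2,3-bis(4-methoxybenzyl)-1,4-bis[(R)-4-isopropyl-2-oxo-1,3-oxazolidin-3-yl]butane-1,4-dione | COc1ccc(cc1)C[C@H](C(=O)N1C(=O)OC[C@H]1C(C)C)[C@@H](C(=O)N1C(=O)OC[C@H]1C(C)C)Cc1ccc(OC)cc1 | intermediate
5 | (2S,3S)-2,3-bis(4-methoxybenzyl)butanedioic acid | COc1ccc(cc1)C[C@H](C(=O)O)[C@@H](C(=O)O)Cc1ccc(OC)cc1 | intermediate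
6 | (3R,3aR,6R,6aR)-3,6-bis(4-methoxyphenyl)tetrahydrofuro[3,4-c]furan-1,4-dione | O=C1O[C@@H](c3ccc(OC)cc3)[C@H]2[C@@H]1[C@H](c3ccc(OC)cc3)OC2=O | intermediate
7 | (2R,3R)-2,3-bis[(R)-hydroxy(4-methoxyphenyl)methyl]-N1,N4-dimethoxy-N1,N4-dimethylbutanediamide | COc1ccc(cc1)[C@H](O)[C@H](C(=O)N(C)OC)[C@@H](C(=O)N(C)OC)[C@@H](O)c1ccc(OC)cc1 | intermediate
8 | [3,5-bis(benzyloxy)phenyl]boronic acid | OB(O)c1cc(OCc2ccccc2)cc(OCc2ccccc2)c1 | starting material
9 | (2R,3R)-2,3-bis{(R)-[3,5-bis(benzyloxy)phenoxy](4-methoxyphenyl)methyl}-N1,N4-dimethoxy-N1,N4-dimethylbutanediamide | COc1ccc(cc1)[C@H](Oc1cc(OCc2ccccc2)cc(OCc2ccccc2)c1)[C@H](C(=O)N(C)OC)[C@@H](C(=O)N(C)OC)[C@@H](Oc1cc(OCc2ccccc2)cc(OCc2ccccc2)c1)c1ccc(OC)cc1 | intermediate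
10 | (2R,3R)-2,3-bis{(R)-[3,5-bis(benzyloxy)phenoxy](4-methoxyphenyl)methyl}butanedial | COc1ccc(cc1)[C@H](Oc1cc(OCc2ccccc2)cc(OCc2ccccc2)c1)[C@H](C=O)[C@@H](C=O)[C@@H](Oc1cc(OCc2ccccc2)cc(OCc2ccccc2)c1)c1ccc(OC)cc1 | intermediate
11 | (2R,3R)-2,3-bis{(R)-[3,5-bis(benzyloxy)phenoxy](4-methoxyphenyl)methyl}butanedioic acid | COc1ccc(cc1)[C@H](Oc1cc(OCc2ccccc2)cc(OCc2ccccc2)c1)[C@H](C(=O)O)[C@@H](C(=O)O)[C@@H](Oc1cc(OCc2ccccc2)cc(OCc2ccccc2)c1)c1ccc(OC)cc1 | intermediate
12 | (3R,4R)-3,4-bis{(R)-[3,5-bis(benzyloxy)phenoxy](4-methoxyphenyl)methyl}oxolane-2,5-dione | COc1ccc(cc1)[C@H](Oc1cc(OCc2ccccc2)cc(OCc2ccccc2)c1)[C@@H]3C(=O)OC(=O)[C@H]3[C@@H](Oc1cc(OCc2ccccc2)cc(OCc2ccccc2)c1)c1ccc(OC)cc1 | intermediate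
13 | (2R,3R)-3-[3,5-bis(benzyloxy)phenoxy]-2-[(2R,3R)-5,7-bis(benzyloxy)-2-(4-methoxyphenyl)-4-oxochroman-3-yl]-3-(4-methoxyphenyl)propanoic acid | COc1ccc([C@@H]2Oc3cc(OCc4ccccc4)cc(OCc4ccccc4)c3C(=O)[C@@H]2[C@@H](C(=O)O)[C@@H](Oc2cc(OCc3ccccc3)cc(OCc3ccccc3)c2)c2ccc(OC)cc2)cc1 | intermediate
14 | mixed anhydride of 13 with trifluoroacetic acid | COc1ccc([C@@H]2Oc3cc(OCc4ccccc4)cc(OCc4ccccc4)c3C(=O)[C@@H]2[C@@H](C(=O)OC(=O)C(F)(F)F)[C@@H](Oc2cc(OCc3ccccc3)cc(OCc3ccccc3)c2)c2ccc(OC)cc2)cc1 | intermediate
15 | (2R,3R,2''R,3''R)-5,7,5'',7''-tetrakis(benzyloxy)-4',4'''-dimethoxy-3,3''-biflavanone | COc1ccc([C@@H]2Oc3cc(OCc4ccccc4)cc(OCc4ccccc4)c3C(=O)[C@@H]2[C@H]2C(=O)c3c(OCc4ccccc4)cc(OCc4ccccc4)cc3O[C@H]2c2ccc(OC)cc2)cc1 | intermediate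
16 | (2R,3R,2''R,3''R)-5,7,5'',7''-tetrahydroxy-4',4'''-dimethoxy-3,3''-biflavanone | COc1ccc([C@@H]2Oc3cc(O)cc(O)c3C(=O)[C@@H]2[C@H]2C(=O)c3c(O)cc(O)cc3O[C@H]2c2ccc(OC)cc2)cc1 | target

Total steps: 10. Longest linear sequence: 10 steps (1 → 16).

Steps most likely to fail

1. Step 6.
- What may go wrong: two hindered secondary carbinols must both be arylated. Sluggish aryl transfer from copper, copper-mediated oxidation of the benzylic alcohols and slow relactonisation may erode conversion.
- Fallback: replace the copper coupling by nucleophilic aromatic substitution on a carbonyl-free relay, as is known for benzylic alkoxides and weakly activated fluoroarenes. It sets out from 6 and comes back at 10.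
- LiAlH4 in THF reduces 6 to the tetraol F1, and TIPSCl with imidazole silylates only the primary hydroxyls to give the bis(silyl ether) F2.
- 1,3-Bis(benzyloxy)-5-fluorobenzene F3 is prepared from 1,3,5-trifluorobenzene, benzyl alcohol and NaH.
- The dipotassium alkoxide of F2 (KN(SiMe3)2, DMSO/THF, 60 °C) displaces fluoride from F3 with retention at carbon and gives the bis(aryl ether) F4.
- Bu4NF then frees the 1,4-diol F5.
- A Swern oxidation, in which both hydroxyls are activated before the amine is added, delivers 10.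

2. Step 9.
- What may go wrong: acid-induced ionisation of the C2–O1 bond with capture by the γ-carboxyl group, stalling at the anhydride stage, or epimerisation at C3.
- Fallback: reverse the order of bond formation. It sets out from 6 and comes back at 15.
- F3 is brominated para to a benzyloxy group (NBS, MeCN, 0 °C) to give 1,5-bis(benzyloxy)-2-bromo-3-fluorobenzene F6.
- Bromine–lithium exchange (n-BuLi, THF, −78 °C) and addition of the aryllithium to both lactone carbonyls of 6 give the bis(β-hydroxy ketone) F7. Over-addition is held back by the hemiketal alkoxide.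
- K2CO3 in DMF at rt then closes both rings C by intramolecular nucleophilic aromatic substitution of the fluoride ortho to each ketone, again with retention at C2.

3. Step 4.
- What may go wrong: loss of the C3 proton from the benzylic cation (dehydrogenation instead of lactonisation), an incomplete second oxidation, or over-oxidation.
- Fallback: switch from hydride abstraction to radical C–H functionalisation. It sets out from 5 and comes back at 6.
- Wohl–Ziegler bromination (NBS, AIBN, PhCF3, reflux) gives the bis(benzylic bromide) F8 as a mixture of epimers at the C–Br carbons.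
- On warming, the γ-carboxyl groups displace bromide through the stabilised cation, and the mixture converges on the exo,exo dilactone 6.

Further compounds
F1 | step 6 | (1R,2S,3S,4R)-2,3-bis(hydroxymethyl)-1,4-bis(4-methoxyphenyl)butane-1,4-diol | COc1ccc(cc1)[C@H](O)[C@H](CO)[C@@H](CO)[C@@H](O)c1ccc(OC)cc1
F2 | step 6 | (1R,2S,3S,4R)-1,4-bis(4-methoxyphenyl)-2,3-bis[(triisopropylsilyloxy)methyl]butane-1,4-diol | COc1ccc(cc1)[C@H](O)[C@H](CO[Si](C(C)C)(C(C)C)C(C)C)[C@@H](CO[Si](C(C)C)(C(C)C)C(C)C)[C@@H](O)c1ccc(OC)cc1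
F3 | step 6 | 1,3-bis(benzyloxy)-5-fluorobenzene | Fc1cc(OCc2ccccc2)cc(OCc2ccccc2)c1
F4 | step 6 | bis[3,5-bis(benzyloxy)phenyl] ether of F2 (configuration unchanged) | COc1ccc(cc1)[C@H](Oc1cc(OCc2ccccc2)cc(OCc2ccccc2)c1)[C@H](CO[Si](C(C)C)(C(C)C)C(C)C)[C@@H](CO[Si](C(C)C)(C(C)C)C(C)C)[C@@H](Oc1cc(OCc2ccccc2)cc(OCc2ccccc2)c1)c1ccc(OC)cc1
F5 | step 6 | (2S,3S)-2,3-bis{(R)-[3,5-bis(benzyloxy)phenoxy](4-methoxyphenyl)methyl}butane-1,4-diol | COc1ccc(cc1)[C@H](Oc1cc(OCc2ccccc2)cc(OCc2ccccc2)c1)[C@H](CO)[C@@H](CO)[C@@H](Oc1cc(OCc2ccccc2)cc(OCc2ccccc2)c1)c1ccc(OC)cc1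
F6 | step 9 | 1,5-bis(benzyloxy)-2-bromo-3-fluorobenzene | Fc1cc(OCc2ccccc2)cc(OCc2ccccc2)c1Br
F7 | step 9 | (2R,3R)-1,4-bis[2,4-bis(benzyloxy)-6-fluorophenyl]-2,3-bis[(R)-hydroxy(4-methoxyphenyl)methyl]butane-1,4-dione | COc1ccc(cc1)[C@H](O)[C@H](C(=O)c1c(F)cc(OCc2ccccc2)cc1OCc1ccccc1)[C@@H](C(=O)c1c(F)cc(OCc2ccccc2)cc1OCc1ccccc1)[C@@H](O)c1ccc(OC)cc1
F8 | step 4 | (2S,3S)-2,3-bis[bromo(4-methoxyphenyl)methyl]butanedioic acid (epimers at the C–Br carbons) | COc1ccc(cc1)C(Br)[C@H](C(=O)O)[C@@H](C(=O)O)C(Br)c1ccc(OC)cc1
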